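Left-handed substrate is left over in delta, the flask asked about: 39.8% of the charge at 40.0 h, beside left-handed product flat at 10.2%.

| setting | delta | theta | flask |
|---|---|---|---|
| left-handed substrate | 0.20 M | 0.20 M | 0.20 M |
| right-handed substrate | 0.20 M | 0.20 M | 0.20 M |
| coupling partner | 1.5 equiv | 2.2 equiv | 1.50 equiv |
| free catalyst | 5 mol% | 5 mol% | 5 mol% |
| impurity | 15 mM | 15 mM | 15 mM |
| remark | the very flask that is asked about, followed so far | run made earlier |  |
| time |  |  | 3.0 d |

| run | time / h | left-handed product / % | left-handed substrate / % |
|---|---|---|---|
| delta | 5.00 | 10.7 | 40.2 |
| delta | 15.0 | 9.8 | 39.7 |
| delta | 30.0 | 10.2 | 39.9 |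
| delta | 40.0 | 10.2 | 39.8 |
| theta | 0.333 | 10.2 | 40.1 |
| theta | 1.00 | 13.0 | 36.9 |
| theta | 2.00 | 13.5 | 36.5 |
| theta | 3.00 | 13.3 | 36.9 |

(readings scatter by 0.3 percentage points)

- birch: change nothing and wait 40 h more
- cedar: at 3.0 d add free catalyst, 100% of the amount charged, then wait 40 h
- ash: at 3.0 d add coupling partner, 100% of the amount charged, then wait 40 h
- alder: at 3.0 d take out 90% of the left-handed product then present, then wait 40 h

- free catalyst is single-handed; left-handed substrate and right-handed substrate are mirror images of each other, charged as a racemate, each of them at the stated concentration
- what is taken out of left-handed product is counted as made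
- the numbers in the tables scatter by 0.3 percentage points (one standard deviation)
- steps that have been proposed: free catalyst + left-handed substrate <-> catalyst intermediate A; free catalyst + right-handed substrate <-> catalyst intermediate B; coupling partner + catalyst intermediate A -> free catalyst + left-handed product; coupling partner + catalyst intermediate B -> free catalyst + right-handed product; free catalyst + impurity -> spent catalyst A; coupling partner + free catalyst -> spent catalyst B
- additions bring no volume worth counting

- left-handed product, in percent of the left-handed substrate and right-handed substrate together first charged, at 3.0 d
- the remedy with the largest gain of left-handed product, or "none" below 2 percentage points (birch / cedar / ash / alder / none)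
- left-handed product present, with what was taken out counted in, in percent of the left-handed substrate and right-handed substrate together first charged, after cedar
- left-handed product present, with what was taken out counted in, in percent of the left-handed substrate and right-handed substrate together first charged, after ash

So I read the rate, and theta shows it best. There left-handed product grows at 0.306 h⁻¹ of the charge up to 0.333 h, then at 0.0420 h⁻¹ up to 1.00 h, a fall by a factor 7.29. What slows it? Left-handed substrate, counted even from the charge, multiplies the rate by 0.738, while the rate itself has been multiplied by 0.137. Coupling partner, charged at 2.2 equiv, has given 0.0520 M to left-handed product. These are corrections; the large term is live catalyst lost.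

Who takes it? Coupling partner speeds turnover and its own kill alike, so that kill alone gives a plateau free of partner. Yet theta's plateau, 13.3%, stands 1.30 times delta's, on a partner ratio of 1.47. I charge the loss mainly to impurity, one catalyst per impurity.

My quantity is −5.00 mM, the catalyst margin: catalyst charged minus impurity charged. Negative, it makes catalyst the limiting reagent of that titration, so the rate dies with impurity still present. Waiting, coupling partner and taking out product leave the margin as it is, and I hold 10.2%. Cedar adds 10.0 mM, which lifts the margin to 5.00 mM. At theta's early rate scaled to that surplus, the leftover clears in about 2.60 h, shorter than 40 h. So I expect cedar close to 50.0%, the left-handed share of the charge.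

The forecast says 10.2% now, cedar best, 32% after cedar and 10.2% after ash: “Fresh catalyst first titrates this”. On cedar my reckoning stands higher than its number.

The flask gives 10.3% now, 10.3% after ash, and cedar as best at 47.8%, a gain of 38 percentage points. My margin after cedar, 5.00 mM, and the forecast's about 4 mM effective are both surpluses; they part on what that surplus yields, 47.8% in the flask against the forecast's 32%. In the simulated run of the flask with the step from free catalyst and impurity to spent catalyst A taken away, cedar brings 0 points.

    free catalyst + left-handed substrate ⇌ catalyst intermediate A (K = 3.60 M⁻¹, k = 1350 M⁻¹ h⁻¹)
    free catalyst + right-handed substrate ⇌ catalyst intermediate B (K = 2.58 M⁻¹, k = 298 M⁻¹ h⁻¹)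
    coupling partner + catalyst intermediate A → free catalyst + left-handed product (k = 231 M⁻¹ h⁻¹)
    coupling partner + catalyst intermediate B → free catalyst + right-handed product (k = 73.8 M⁻¹ h⁻¹)
    free catalyst + impurity → spent catalyst A (k = 895 M⁻¹ h⁻¹)
    coupling partner + free catalyst → spent catalyst B (k = 0.515 M⁻¹ h⁻¹)

In the neighbouring flask, the same recipe with 20 mol% of free catalyst, the margin is 25.0 mM, so the rate should outlast impurity. It gives 48.1% at 72.0 h, with impurity at 0% and free catalyst at 45.2% of its charge.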